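Positions follow carotenoid numbering (ring A C1–C6, chain C7–C15, primes for the unsubstituted half).

**Plan**
- Retrosynthetic cuts, in order: the ester C–O bond at C3; the C11=C12 alkene (Wittig, C15 phosphonium salt plus C25 β-apo-12'-carotenal from retinal); C10–C11 and C9–C10 back to (3R)-3-hydroxy-β-ionone; the ring bond C3–C4; then C6–C7 (Heck) and C1–C2 (allylation) of the open chain.
- Enabling feature: in ring A the carbinol C3 is the neighbour of C4, and C4 sits at the ε-position of the dienone C9(=O)–C8=C7–C6=C5 of 3-hydroxy-β-ionone. With C4 still a methyl of an isopropylidene group, an achiral keto aldehyde can close ring A onto its own C3 aldehyde.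
- Forward: diisopropyl ketone, allyl bromide and but-3-en-2-one give the acyclic C13 keto aldehyde (steps 1–5); ring A closes in step 6; the chain grows to the C15 salt (steps 7–8), is joined to the C25 aldehyde (steps 9–12), and the palmitoleate goes on last (step 13). The unsubstituted ring arrives intact with retinal.
- Stereochemistry: C3 (R) is the only stereocentre; it is set by the chiral primary amine in step 6 and its C–O bond is never broken afterwards. The E-alkenes come from Heck, Horner–Wadsworth–Emmons and Wittig/thermal isomerisation; the 9Z alkene is bought with palmitoleic acid.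

Key step: step 6

Assumption: the sense of induction of the cinchona amine at C3 cannot be assigned in advance; the pseudoenantiomer that gives 3R is chosen by trial.

**Step 1**
Reactants: 1 2,4-dimethylpentan-3-one (diisopropyl ketone); 2 3-bromoprop-1-ene (allyl bromide)
Product: 3 2,4,4-trimethylhept-6-en-3-one
Conditions: LiN(iPr)2 (1.05 equiv), THF, −78 to 0 °C; then 2, 0 °C to rt
Reagents that add atoms: none
Why: Enolate alkylation: the single possible enolate of the symmetrical ketone is C-allylated by the reactive allylic bromide (SN2), which creates the quaternary carbon that becomes C1 of ring A; no stereocentre is formed.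

**Step 2**
Reactants: 3 2,4,4-trimethylhept-6-en-3-one
Product: 5 6,6-dimethoxy-2,4,4-trimethylhexan-3-one, via 3,3,5-trimethyl-4-oxohexanal 4 (not isolated)
Conditions: O3, CH2Cl2/MeOH, −78 °C; Me2S, −78 °C to rt; then HC(OMe)3, TsOH·H2O (cat.), rt
Reagents that add atoms: ozone, [O-][O+]=O (the aldehyde oxygen of 4); trimethyl orthoformate, COC(OC)OC, with methanol, CO (the two methoxy groups of 5)
Why: Ozonolysis of the terminal alkene with reductive work-up gives the aldehyde (future C3), which is converted in the same flask into its dimethyl acetal by orthoester-driven acetalisation, while the ketone between a quaternary and an isopropyl carbon is too hindered to ketalise.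

**Step 3**
Reactants: 5 6,6-dimethoxy-2,4,4-trimethylhexan-3-one
Product: 6 6,6-dimethoxy-2,4,4-trimethylhex-2-en-3-yl trifluoromethanesulfonate
Conditions: KN(SiMe3)2 (1.3 equiv), THF, −78 to 0 °C; then Comins' reagent, −78 °C to rt
Reagents that add atoms: N-(5-chloropyridin-2-yl)-1,1,1-trifluoro-N-(trifluoromethylsulfonyl)methanesulfonamide (Comins' reagent), O=S(=O)(N(c1ccc(Cl)cn1)S(=O)(=O)C(F)(F)F)C(F)(F)F
Why: Enol triflate formation: the ketone can enolise only towards the isopropyl methine, so O-sulfonylation of the potassium enolate should give one tetrasubstituted enol triflate with no alkene geometry to control, and the acetal is inert to the base.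

**Step 4**
Reactants: 6 6,6-dimethoxy-2,4,4-trimethylhex-2-en-3-yl trifluoromethanesulfonate; 7 but-3-en-2-one
Product: 8 (3E)-8,8-dimethoxy-6,6-dimethyl-5-(propan-2-ylidene)oct-3-en-2-one
Conditions: Pd(OAc)2 (10 mol %), PPh3 (20 mol %), Et3N, DMF, 75 °C; 7 in excess
Reagents that add atoms: none
Why: Mizoroki–Heck reaction of an alkenyl triflate with an electron-poor alkene: oxidative addition to zerovalent palladium formed in situ, insertion of the enone at its terminal carbon and syn β-hydride elimination should give the E-dienone (C6–C7 bond).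

**Step 5**
Reactants: 8 (3E)-8,8-dimethoxy-6,6-dimethyl-5-(propan-2-ylidene)oct-3-en-2-one
Product: 9 (5E)-3,3-dimethyl-7-oxo-4-(propan-2-ylidene)oct-5-enal
Conditions: 2 M HCl, THF, 0 °C to rt
Reagents that add atoms: water, O
Why: Acid-catalysed acetal hydrolysis frees the aldehyde; the dienone carries no acid-labile group, and under these conditions neither the aldehyde enol nor the alkene can reach the other carbonyl through a ring of reasonable size.

**Step 6**
Reactants: 9 (5E)-3,3-dimethyl-7-oxo-4-(propan-2-ylidene)oct-5-enal
Product: 10 (3E)-4-[(4R)-4-hydroxy-2,6,6-trimethylcyclohex-1-en-1-yl]but-3-en-2-one ((3R)-3-hydroxy-β-ionone)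
Conditions: 9-amino-9-deoxy-epi-quinidine or 9-amino-9-deoxy-epi-quinine (20 mol %, whichever leads to the 3R series), 2-fluorobenzoic acid (40 mol %), toluene (0.02 M), 40 °C
Reagents that add atoms: none
Why: Proposed new method: the primary amine condenses with the C9 methyl ketone, the iminium ion loses a proton from either ε-methyl group of the isopropylidene (both lead to the same linear trienamine N–C9=C8–C7=C6–C5=C4H2), the terminal carbon C4 adds to the C3 aldehyde, and hydrolysis of the dienyl iminium ion releases 10 and the amine. The nearest precedents are enamine-mediated intramolecular aldolisations, the trienamine mode of 2,4-dienones under 9-amino-9-deoxy-epi-cinchona catalysis and enantioselective bis-vinylogous Mukaiyama aldol reactions of silyl trienol ethers. Ring A closes in a 6-(enolendo)-exo-trig mode, with C4 and C5 of the nucleophilic double bond inside the new ring and the aldehyde C=O outside it. The R configuration at C3 is set by the catalyst, whose protonated quinuclidine should hold the aldehyde by a hydrogen bond while the cinchona scaffold exposes a single carbonyl face to C4. The step needs ε-attack rather than α-attack and one aldehyde face: γ-attack from C6 would give a cyclobutane, attack from C8 would give a deconjugated β-hydroxy ketone and is shielded by the amine bound next to it, the enamines at C10 or at the aldehyde have no unstrained ring to close, and only ε-attack returns a fully conjugated tetrasubstituted dienone. High dilution suppresses intermolecular aldol addition, and the reaction is stopped at full conversion so that retro-aldol equilibration or loss of water does not erode the stereocentre.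

**Step 7**
Reactants: 10 (3R)-3-hydroxy-β-ionone; 11 vinylmagnesium bromide
Product: 12 (1E)-1-[(4R)-4-hydroxy-2,6,6-trimethylcyclohex-1-en-1-yl]-3-methylpenta-1,4-dien-3-ol (both epimers at the new tertiary carbinol)
Conditions: 11 (3 equiv), THF, −20 to 0 °C; aq. NH4Cl
Reagents that add atoms: none
Why: Grignard 1,2-addition to the methyl ketone of a β-ionone-type dienone (the hindered C7 disfavours conjugate addition); one equivalent is consumed by the C3 hydroxyl, C3 is untouched, and the new carbinol centre is erased in the next step.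

**Step 8**
Reactants: 12 the dienediol from step 7
Product: 13 [(2E,4E)-5-[(4R)-4-hydroxy-2,6,6-trimethylcyclohex-1-en-1-yl]-3-methylpenta-2,4-dien-1-yl](triphenyl)phosphonium bromide
Conditions: PPh3·HBr (1.05 equiv), MeOH, 0 °C to rt; crystallisation
Reagents that add atoms: triphenylphosphine hydrobromide, [Br-].[PH+](c1ccccc1)(c1ccccc1)c1ccccc1
Why: Acid-promoted ionisation of the tertiary bis-allylic alcohol to a pentadienyl cation and capture by PPh3 at the primary terminus (SN1 with allylic transposition) should give the conjugated E,E-dienyl phosphonium salt, while the secondary C3 alcohol does not ionise.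

**Step 9**
Reactants: 14 all-trans-retinal; 15 ethyl (2E)-4-(diethoxyphosphoryl)-2-methylbut-2-enoate
Product: 16 ethyl (2E,4E,6E,8E,10E,12E)-2,7,11-trimethyl-13-(2,6,6-trimethylcyclohex-1-en-1-yl)trideca-2,4,6,8,10,12-hexaenoate (ethyl β-apo-12'-carotenoate)
Conditions: 15, n-BuLi, THF, −78 °C; then 14, −78 to 0 °C, dark
Reagents that add atoms: none
Why: Horner–Wadsworth–Emmons olefination: the lithiated vinylogous phosphonoacetate reacts at the carbon next to phosphorus with the polyenal and should give the new disubstituted alkene E, extending retinal by the C5 unit.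

**Step 10**
Reactants: 16 ethyl β-apo-12'-carotenoate
Product: 17 (2E,4E,6E,8E,10E,12E)-2,7,11-trimethyl-13-(2,6,6-trimethylcyclohex-1-en-1-yl)trideca-2,4,6,8,10,12-hexaen-1-ol (β-apo-12'-carotenol)
Conditions: iBu2AlH (2.5 equiv), CH2Cl2, −78 °C; aq. potassium sodium tartrate
Reagents that add atoms: none
Why: Hydride 1,2-reduction of the conjugated ester by the aluminium hydride gives the allylic alcohol and leaves the polyene untouched.

**Step 11**
Reactants: 17 β-apo-12'-carotenol
Product: 18 (2E,4E,6E,8E,10E,12E)-2,7,11-trimethyl-13-(2,6,6-trimethylcyclohex-1-en-1-yl)trideca-2,4,6,8,10,12-hexaenal (β-apo-12'-carotenal)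
Conditions: MnO2 (excess), CH2Cl2, rt, dark
Reagents that add atoms: none
Why: MnO2 oxidation is selective for the allylic (polyenylic) primary alcohol and stops at the aldehyde.

**Step 12**
Reactants: 13 the (3R)-C15 phosphonium bromide; 18 β-apo-12'-carotenal
Product: 20 (3R)-β,β-caroten-3-ol ((3R)-β-cryptoxanthin, all-E), via (11Z)-β-cryptoxanthin 19 (not isolated)
Conditions: NaOMe, MeOH/CH2Cl2, 0 °C to rt, dark; then heptane, reflux, N2; crystallisation
Reagents that add atoms: none
Why: Wittig olefination of the polyenal with the semi-stabilised C15 ylide forms C11=C12 as an E/Z mixture, and the sterically hindered 11Z isomer should isomerise thermally to the all-E carotenoid, which crystallises; the free C3 hydroxyl is tolerated and C3 is not affected.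

**Step 13**
Reactants: 20 (3R)-β-cryptoxanthin; 21 palmitoleic acid ((9Z)-hexadec-9-enoic acid)
Product: 22 (3R)-β,β-caroten-3-yl (9Z)-hexadec-9-enoate (CNP0382087.1)
Conditions: DCC, DMAP (cat.), CH2Cl2, rt, dark, Ar
Reagents that add atoms: none
Why: Steglich esterification (carbodiimide activation, DMAP acyl transfer) acylates the secondary C3 alcohol with retention because the C3–O bond is not broken, and the neutral room-temperature conditions leave the 9Z alkene and the polyene unchanged.

**Compound list**

1 | 2,4-dimethylpentan-3-one | CC(C)C(=O)C(C)C | starting material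
2 | 3-bromoprop-1-ene (allyl bromide) | C=CCBr | starting material
3 | 2,4,4-trimethylhept-6-en-3-one | CC(C)C(=O)C(C)(C)CC=C | intermediate
4 | 3,3,5-trimethyl-4-oxohexanal | CC(C)C(=O)C(C)(C)CC=O | intermediate (not isolated)
5 | 6,6-dimethoxy-2,4,4-trimethylhexan-3-one | CC(C)C(=O)C(C)(C)CC(OC)OC | intermediate
6 | 6,6-dimethoxy-2,4,4-trimethylhex-2-en-3-yl trifluoromethanesulfonate | CC(C)=C(OS(=O)(=O)C(F)(F)F)C(C)(C)CC(OC)OC | intermediate
7 | but-3-en-2-one | CC(=O)C=C | starting material
8 | (3E)-8,8-dimethoxy-6,6-dimethyl-5-(propan-2-ylidene)oct-3-en-2-one | CC(=O)/C=C/C(=C(C)C)C(C)(C)CC(OC)OC | intermediate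
9 | (5E)-3,3-dimethyl-7-oxo-4-(propan-2-ylidene)oct-5-enal | CC(=O)/C=C/C(=C(C)C)C(C)(C)CC=O | intermediate (key-step precursor)
10 | (3E)-4-[(4R)-4-hydroxy-2,6,6-trimethylcyclohex-1-en-1-yl]but-3-en-2-one, (3R)-3-hydroxy-β-ionone | O[C@@H]1CC(C)=C(/C=C/C(C)=O)C(C)(C)C1 | intermediate (key-step product)
11 | vinylmagnesium bromide | C=C[Mg]Br | starting material
12 | (1E)-1-[(4R)-4-hydroxy-2,6,6-trimethylcyclohex-1-en-1-yl]-3-methylpenta-1,4-dien-3-ol (epimers at the tertiary carbinol) | O[C@@H]1CC(C)=C(/C=C/C(C)(O)C=C)C(C)(C)C1 | intermediate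
13 | [(2E,4E)-5-[(4R)-4-hydroxy-2,6,6-trimethylcyclohex-1-en-1-yl]-3-methylpenta-2,4-dien-1-yl](triphenyl)phosphonium bromide | [Br-].O[C@@H]1CC(C)=C(/C=C/C(C)=C/C[P+](c2ccccc2)(c2ccccc2)c2ccccc2)C(C)(C)C1 | intermediate
14 | all-trans-retinal | O=C/C=C(C)/C=C/C=C(C)/C=C/C1=C(C)CCCC1(C)C | starting material
15 | ethyl (2E)-4-(diethoxyphosphoryl)-2-methylbut-2-enoate | CCOC(=O)/C(C)=C/CP(=O)(OCC)OCC | starting material
16 | ethyl β-apo-12'-carotenoate | CCOC(=O)/C(C)=C/C=C/C=C(C)/C=C/C=C(C)/C=C/C1=C(C)CCCC1(C)C | intermediate
17 | β-apo-12'-carotenol | OC/C(C)=C/C=C/C=C(C)/C=C/C=C(C)/C=C/C1=C(C)CCCC1(C)C | intermediate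
18 | β-apo-12'-carotenal | O=C/C(C)=C/C=C/C=C(C)/C=C/C=C(C)/C=C/C1=C(C)CCCC1(C)C | intermediate
19 | (3R,11Z)-β-cryptoxanthin, the part of the crude olefination product that is isomerised in the flask | O[C@@H]1CC(C)=C(\C=C\C(C)=C\C=C/C(C)=C/C=C/C=C(C)/C=C/C=C(C)/C=C/C2=C(C)CCCC2(C)C)C(C)(C)C1 | intermediate (not isolated)
20 | (3R)-β-cryptoxanthin, all-E | O[C@@H]1CC(C)=C(/C=C/C(C)=C/C=C/C(C)=C/C=C/C=C(C)/C=C/C=C(C)/C=C/C2=C(C)CCCC2(C)C)C(C)(C)C1 | intermediate
21 | palmitoleic acid | CCCCCC/C=C\CCCCCCCC(=O)O | starting material
22 | (3R)-β,β-caroten-3-yl (9Z)-hexadec-9-enoate | CCCCCC/C=C\CCCCCCCC(=O)O[C@@H]1CC(C)=C(/C=C/C(C)=C/C=C/C(C)=C/C=C/C=C(C)/C=C/C=C(C)/C=C/C2=C(C)CCCC2(C)C)C(C)(C)C1 | target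

**Step count**

Total: 13 steps. Longest linear sequence: 10 steps (steps 1–8, 12, 13); the C25 branch (steps 9–11) joins at step 12.

**Steps most likely to fail**

Step 6 (proposed new method). The amine may be tied up as the aldimine of the C3 aldehyde, or the twisted dienone may not be deprotonated at the ε-methyl, so that no cyclisation occurs. The adduct may also lose water through its own trienamine, retro-aldol equilibration may erode the enantiomeric purity, and the remote carbon may be too far from the catalyst for good face selection. The fallback uses known chiral-pool chemistry. It sets out from but-3-en-2-one 7 and purchased (4R,6R)-4-hydroxy-2,2,6-trimethylcyclohexanone (C[C@@H]1C[C@@H](O)CC(C)(C)C1=O), and comes back to the route at 10. The hydroxy ketone is silylated (TBSCl, imidazole, DMF) to (4R,6R)-4-{[tert-butyl(dimethyl)silyl]oxy}-2,2,6-trimethylcyclohexanone F1. Its only enolisable position is deprotonated with LiN(iPr)2 and the enolate trapped with PhNTf2 to give (4R)-4-{[tert-butyl(dimethyl)silyl]oxy}-2,6,6-trimethylcyclohex-1-en-1-yl trifluoromethanesulfonate F2. Heck coupling of F2 with 7 (Pd(OAc)2, PPh3, Et3N, DMF) gives (3E)-4-[(4R)-4-{[tert-butyl(dimethyl)silyl]oxy}-2,6,6-trimethylcyclohex-1-en-1-yl]but-3-en-2-one F3, and TBAF in THF releases 10. The C3 stereocentre then comes from the purchased ketone.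

Step 4. Insertion of the enone into the congested, fully substituted alkenyl–palladium bond may be so slow that reduction or hydrolysis of the triflate and polymerisation of the enone take over. The fallback sets out from 6 and comes back at 8, replacing the insertion by transmetalation of a slim acetylide. Sonogashira coupling of 6 with but-3-yn-2-ol (PdCl2(PPh3)2, CuI, Et3N, DMF) gives 8,8-dimethoxy-6,6-dimethyl-5-(propan-2-ylidene)oct-3-yn-2-ol F4. Hydroxyl-directed trans-reduction of the propargylic alcohol with LiAlH4 in THF gives (3E)-8,8-dimethoxy-6,6-dimethyl-5-(propan-2-ylidene)oct-3-en-2-ol F5, and MnO2 in CH2Cl2 oxidises F5 to 8.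

Step 3. Enolisation of the ketone between a quaternary and an isopropyl carbon may stay incomplete, or the hindered enolate may be sulfonylated too slowly, so that ketone is returned. The fallback sets out from 5 and comes back at 8, making the alkenyl electrophile without an enolate. Hydrazine hydrate (EtOH, Et3N, reflux) converts 5 into (6,6-dimethoxy-2,4,4-trimethylhexan-3-ylidene)hydrazine F6. Barton iodination (I2, tetramethylguanidine, Et2O) turns F6 into 3-iodo-6,6-dimethoxy-2,4,4-trimethylhex-2-ene F7. Heck coupling of F7 with 7 (Pd(OAc)2, Et3N, DMF), which profits from the easier oxidative addition of the iodide, gives 8.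

**Further compounds**

F1 | step 6 | (4R,6R)-4-{[tert-butyl(dimethyl)silyl]oxy}-2,2,6-trimethylcyclohexanone | C[C@@H]1C[C@@H](O[Si](C)(C)C(C)(C)C)CC(C)(C)C1=O
F2 | step 6 | (4R)-4-{[tert-butyl(dimethyl)silyl]oxy}-2,6,6-trimethylcyclohex-1-en-1-yl trifluoromethanesulfonate | CC(C)(C)[Si](C)(C)O[C@@H]1CC(C)=C(OS(=O)(=O)C(F)(F)F)C(C)(C)C1
F3 | step 6 | (3E)-4-[(4R)-4-{[tert-butyl(dimethyl)silyl]oxy}-2,6,6-trimethylcyclohex-1-en-1-yl]but-3-en-2-one | CC(C)(C)[Si](C)(C)O[C@@H]1CC(C)=C(/C=C/C(C)=O)C(C)(C)C1
F4 | step 4 | 8,8-dimethoxy-6,6-dimethyl-5-(propan-2-ylidene)oct-3-yn-2-ol | CC(O)C#CC(=C(C)C)C(C)(C)CC(OC)OC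
F5 | step 4 | (3E)-8,8-dimethoxy-6,6-dimethyl-5-(propan-2-ylidene)oct-3-en-2-ol | CC(O)/C=C/C(=C(C)C)C(C)(C)CC(OC)OC
F6 | step 3 | (6,6-dimethoxy-2,4,4-trimethylhexan-3-ylidene)hydrazine | CC(C)C(=NN)C(C)(C)CC(OC)OC
F7 | step 3 | 3-iodo-6,6-dimethoxy-2,4,4-trimethylhex-2-ene | CC(C)=C(I)C(C)(C)CC(OC)OC
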